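**Retrosynthetic overview**
1. The ten-membered ring is closed last: target 36 from enyne 34 by ring-closing enyne metathesis, which forms C3=C4 and C5=C16 together.
2. 34 comes from aldehyde 27 and chloroallenylzinc 30 (C6–C7 bond, anti Cl/O) with closure of the γ-lactone; 27 comes from a propionate aldol on α-acetoxy enone 22 (C8–C17) and ozonolysis.
3. 22 comes from ester 11 by acetylide acylation, C11-hydroxyl-directed reduction at C9 and a Meyer–Schuster shift; the ring oxygens come from α-face osmylation of a cyclohexadiene and a hydroxyl-directed epoxidation.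
4. The six-membered ring is made first: a hydrogen-bond-catalysed Diels–Alder reaction of aminosiloxydiene 3 with enal ester 4 sets C1 (quaternary) and C10; a chelation-controlled vinyl addition then sets C2.
5. Ring order: cyclohexene, epoxide, γ-lactone, ten-membered ring.

Conventions: briarane numbering (C1–C20; C18 = methyl on C17, C19 = lactone carbonyl) is used for every intermediate. α is the face of the six-membered ring that carries H-10, β the face that carries the C1 methyl. TBS = tert-butyldimethylsilyl, TES = triethylsilyl, TMS = trimethylsilyl.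

Assumption: 1, 4, 12, 23 and 28 are bought (all achiral), and the enantiomer of the TADDOL catalyst that gives the C1/C10 configuration shown is used.

**Step 1**
Reactants: 1 (E)-1-(dimethylamino)pent-1-en-3-one
Product: 3 (1E,3Z)-3-(TBS-oxy)-N,N-dimethylpenta-1,3-dien-1-amine, via potassium dienolate 2 (not isolated)
Conditions: KN(SiMe3)2, THF, −78 °C; TBSCl, −78 → 23 °C
Reagents that add atoms: tert-butyldimethylsilyl chloride, CC(C)(C)[Si](C)(C)Cl
Why: α′-Deprotonation of the vinylogous amide gives the Z-enolate, which is silylated on oxygen (silyl enol ether formation) to the 1-amino-3-siloxydiene; no stereocentre is formed.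

**Step 2**
Reactants: 3 (1E,3Z)-3-(TBS-oxy)-N,N-dimethylpenta-1,3-dien-1-amine; 4 ethyl (E)-3-methyl-4-oxobut-2-enoate
Product: 5 cycloadduct ethyl 5-(dimethylamino)-6-formyl-2,6-dimethyl-3-(TBS-oxy)cyclohex-3-ene-1-carboxylate (formyl and ester trans)
Conditions: trans-2,2-dimethyl-α,α,α′,α′-tetra(naphth-1-yl)-1,3-dioxolane-4,5-dimethanol (1-naphthyl-TADDOL, 20 mol %, the enantiomer that gives 5), toluene, −78 → −40 °C, 48 h; solvent removed cold, crude used directly
Reagents that add atoms: none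
Why: Proposed new method: a hydrogen-bond-catalysed Diels–Alder reaction of a trisubstituted, β-ester-bearing α-methyl enal with a 4-methyl-1-amino-3-siloxydiene, in which the free hydroxyl of the TADDOL (made more acidic by its internal O–H···O bond) binds the formyl oxygen of s-trans 4 while one naphthyl group shields one enal face, the LUMO coefficient β to the bound aldehyde sends the nucleophilic methyl-bearing diene terminus to the ester carbon (C10) and the amine-bearing terminus to the methyl carbon (C1, quaternary) through an asynchronous formyl-endo transition state, so that C1 and C10 are set in absolute terms by the catalyst and trans to each other by the E geometry of 4 (suprafacial addition), the fumarate-like double activation making up for the extra substituents; closest known reaction: the TADDOL-catalysed Diels–Alder reaction of 1-amino-3-siloxybutadiene with α-substituted acroleins that carry no β-substituent.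

**Step 3**
Reactants: 5 cycloadduct
Product: 8 enone ethyl 2,6-dimethyl-3-oxo-6-[(1S)-1-(TBS-oxy)prop-2-en-1-yl]cyclohex-4-ene-1-carboxylate, via bromomagnesium alkoxide 6 (not isolated), via bis-silyl amino enol ether 7 (not isolated)
Conditions: CH2=CHMgBr, THF, −78 °C; TBSOTf, −78 → −40 °C; 1 N HCl, THF, 0 °C
Reagents that add atoms: vinylmagnesium bromide, C=C[Mg]Br; tert-butyldimethylsilyl triflate, CC(C)(C)[Si](C)(C)OS(=O)(=O)C(F)(F)F
Why: Grignard addition to the neopentyl aldehyde occurs anti to C10 within the six-membered magnesium chelate between the formyl oxygen and the cis C14 dimethylamino group (the same face that Felkin–Anh predicts) and sets C2 (S); the alkoxide is silylated before it can lactonise onto the ester, and acid then hydrolyses the silyl enol ether and eliminates dimethylamine (E1cB) to the enone.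

**Step 4**
Reactants: 8 enone
Product: 10 dienyl triflate ethyl 2,6-dimethyl-6-[(1S)-1-(TBS-oxy)prop-2-en-1-yl]-3-(trifluoromethylsulfonyloxy)cyclohexa-2,4-diene-1-carboxylate, via potassium dienolate 9 (not isolated)
Conditions: KN(SiMe3)2, THF, −78 °C; PhNTf2, −78 → 0 °C
Reagents that add atoms: N-phenylbis(trifluoromethanesulfonimide), O=S(=O)(N(c1ccccc1)S(=O)(=O)C(F)(F)F)C(F)(F)F
Why: C11 is the only enolisable position of the ketone (C1 is quaternary and the ester α-hydrogen is far less acidic), so the cross-conjugated dienolate forms there and is triflated on oxygen (enol triflate formation), which deletes the C11 stereocentre.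

**Step 5**
Reactants: 10 dienyl triflate
Product: 11 diene ester ethyl 2,6-dimethyl-6-[(1S)-1-(TBS-oxy)prop-2-en-1-yl]cyclohexa-2,4-diene-1-carboxylate
Conditions: Pd(OAc)2 (5 mol %), PPh3 (10 mol %), HCO2H, Et3N, DMF, 60 °C
Reagents that add atoms: none
Why: Palladium-catalysed formate reduction of the enol triflate (oxidative addition to zerovalent palladium, decarboxylation of formate, reductive elimination) gives the cyclohexa-1,3-diene without touching the ester or the vinyl group.

**Step 6**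
Reactants: 11 diene ester; 12 2-methyl-2-(trimethylsilyloxy)but-3-yne
Product: 15 ynone (C9 ketone, C8≡C7, C6 = CMe2OTMS), via lithium acetylide 13 (not isolated), via lithium alkynyltrifluoroborate 14 (not isolated)
Conditions: 12, n-BuLi, THF, −78 °C; BF3·OEt2; then 11, −78 °C; aq NH4Cl
Reagents that add atoms: none
Why: The non-basic alkynyltrifluoroborate adds once to the ester because the boron-bound tetrahedral adduct survives until the quench (ynone synthesis from esters), so C9 reaches the ketone level needed for the directed reduction and the allylic C10–H is not deprotonated.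

**Step 7**
Reactants: 15 ynone
Product: 16 11α,12α-diol (C11 methyl β)
Conditions: OsO4 (2 mol %), N-methylmorpholine N-oxide, acetone–H2O, 0 °C
Reagents that add atoms: N-methylmorpholine N-oxide, C[N+]1([O-])CCOCC1; water, O
Why: Catalytic osmylation (Upjohn dihydroxylation) takes the more electron-rich trisubstituted C11=C12 bond of the diene on the α-face, opposite the pseudo-axial C1 methyl and the C10 acyl group, and so sets C11 (OH α, Me β) and C12 (OH α) together as the cis-diol.

**Step 8**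
Reactants: 16 diol
Product: 17 13α,14α-epoxy-11α,12α-diol
Conditions: VO(acac)2 (5 mol %), t-BuOOH, CH2Cl2, 0 °C
Reagents that add atoms: tert-butyl hydroperoxide, CC(C)(C)OO
Why: Vanadium-catalysed hydroxyl-directed epoxidation delivers oxygen to C13=C14 syn to the allylic C12 hydroxyl (helped by the homoallylic C11 hydroxyl), giving the α-epoxide at C13 and C14, while the silylated vinyl carbinol and the ynone are not allylic alcohols and stay intact.

**Step 9**
Reactants: 17 epoxy diol
Product: 18 12-O-TBS ether (C11 hydroxyl free)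
Conditions: TBSOTf (1.1 equiv), 2,6-lutidine, CH2Cl2, −78 °C
Reagents that add atoms: tert-butyldimethylsilyl triflate, CC(C)(C)[Si](C)(C)OS(=O)(=O)C(F)(F)F
Why: Silylation at low temperature takes the secondary C12 hydroxyl and leaves the tertiary C11 hydroxyl free to direct the next step (selective silyl ether formation).

**Step 10**
Reactants: 18 silyl ether
Product: 19 (9S)-propargylic alcohol
Conditions: Me4NBH(OAc)3, MeCN–AcOH (1:1), −30 °C; aq sodium potassium tartrate and NaHCO3, 0 °C
Reagents that add atoms: none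
Why: Hydride is delivered intramolecularly from the C11 alkoxyborohydride through a six-membered transition state (hydroxyl-directed 1,3-anti reduction), so it reaches the ynone carbonyl from the C11 side with the alkynyl group turned away from the two β-methyl groups, which sets C9 (S).

**Step 11**
Reactants: 19 propargylic alcohol
Product: 20 9-O-acetate
Conditions: Ac2O, pyridine, 0 → 23 °C
Reagents that add atoms: acetic anhydride, CC(=O)OC(C)=O
Why: Acetylation without a nucleophilic catalyst takes the secondary propargylic C9 hydroxyl and leaves the tertiary C11 hydroxyl (esterification, no new stereocentre).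

**Step 12**
Reactants: 20 acetate
Product: 22 α-acetoxy enone [C9H(OAc)–C8(=O)–C7H=CMe2], via tertiary propargylic alcohol 21 (not isolated)
Conditions: pyridinium p-toluenesulfonate, MeOH, 0 °C; solvent exchange; ReOCl3(OPPh3)(SMe2) (5 mol %), 1,2-dimethoxyethane, 23 °C
Reagents that add atoms: none
Why: Mild methanolysis frees the tertiary propargylic alcohol, whose rhenium oxo ester undergoes a [3,3] oxygen shift (Meyer–Schuster rearrangement) that places the carbonyl on C8 and gives the isobutenyl ketone, while the C9 acetate cannot bind rhenium and C9 is untouched.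

**Step 13**
Reactants: 22 α-acetoxy enone; 23 methyl propanoate
Product: 26 aldol ester with 8-O-TES and 11-O-TES groups, via lithium enolate 24 (not isolated), via dilithium aldolate 25 (not isolated)
Conditions: 23 (2.3 equiv), LiN(iPr)2, THF–DMPU (4:1), −78 °C; 22, −78 °C, 30 min; Et3SiOTf, −78 → −40 °C
Reagents that add atoms: triethylsilyl triflate, CC[Si](CC)(CC)OS(=O)(=O)C(F)(F)F
Why: Aldol addition of the lithium enolate (methyl cis to OLi) goes 1,2 to the β,β-disubstituted enone, with polar Felkin–Anh attack anti to the C9 acetoxy group setting C8 and a closed Zimmerman–Traxler chair (C9 branch equatorial) placing the C17 methyl syn to the new oxygen, and the alkoxides are trapped as silyl ethers before acetyl migration can start.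

**Step 14**
Reactants: 26 aldol ester
Product: 27 C7 aldehyde
Conditions: O3, pyridine (3 equiv), CH2Cl2, −78 °C, to the Sudan Red 7B end point
Reagents that add atoms: ozone, [O-][O+]=O
Why: Ozone cleaves the electron-rich trisubstituted isobutenyl alkene much faster than the monosubstituted vinyl group next to the silyloxy carbon (ozonolysis, pyridine giving the carbonyl products directly), which unmasks the C7 aldehyde.

**Step 15**
Reactants: 27 aldehyde; 28 3-chloro-1-(trimethylsilyl)prop-1-yne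
Product: 32 γ-lactone with C6 chloride and TMS-alkyne, via lithio carbenoid 29 (not isolated), via chloroallenylzinc bromide 30 (not isolated), via chlorohydrin ester 31 (not isolated)
Conditions: 28, n-BuLi, THF–Et2O, −95 °C; ZnBr2, −95 → −78 °C; 27, −78 → −20 °C; aq NH4Cl; then pyridinium p-toluenesulfonate (cat.), CH2Cl2, 23 °C
Reagents that add atoms: none
Why: The chloroallenylzinc carbenoid adds through a cyclic SE2′ transition state to give the anti chlorohydrin (C6), Felkin–Anh attack anti to the C8 silyloxy group with the smaller C17 branch beside the incoming nucleophile sets C7, and the new hydroxyl closes the five-membered lactone on the methyl ester (propargylation, then lactonisation).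

**Step 16**
Reactants: 32 lactone
Product: 33 2,8,11,12-tetraol with terminal alkyne (9-OAc kept)
Conditions: Bu4NF, AcOH (1:1), THF, 0 → 40 °C
Reagents that add atoms: none
Why: Buffered fluoride removes all five silyl groups (two TBS, two TES, the alkynyl TMS) without acetyl migration, epoxide opening or loss of the propargylic chloride (desilylation).

**Step 17**
Reactants: 33 tetraol
Product: 34 2,12-bis-butanoate
Conditions: (n-PrCO)2O, DMAP, Et3N, CH2Cl2, 23 °C
Reagents that add atoms: butanoic anhydride, CCCC(=O)OC(=O)CCC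
Why: DMAP-catalysed acylation takes the two secondary hydroxyls (C2, C12) and leaves the tertiary C8 and C11 hydroxyls, which is the natural substitution pattern (esterification).

**Step 18**
Reactants: 34 bis-butanoate enyne
Product: 36 target CNP0188106.1, via triene 35 (not isolated)
Conditions: second-generation Grubbs catalyst RuCl2(=CHPh)(PCy3)(H2IMes) (15 mol %), ethene (1 atm), toluene, 60 °C; then argon sparge, dilution to 1 mM, 90 °C
Reagents that add atoms: ethene, C=C
Why: Cross enyne metathesis with ethene turns the alkyne into the 2-substituted butadiene and ring-closing metathesis of the two monosubstituted alkenes under dilution then forms the 3Z,5(16)-diene and the ten-membered ring, the Z geometry being the one the ring accommodates and no stereocentre being touched.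

**Compound list**
1 | (E)-1-(dimethylamino)pent-1-en-3-one | CCC(=O)/C=C/N(C)C | starting material
2 | potassium (1E,3Z)-1-(dimethylamino)penta-1,3-dien-3-olate | C\C=C(/[O-])\C=C\N(C)C.[K+] | intermediate
3 | (1E,3Z)-3-(TBS-oxy)-N,N-dimethylpenta-1,3-dien-1-amine | C\C=C(/O[Si](C)(C)C(C)(C)C)\C=C\N(C)C | intermediate
4 | ethyl (E)-3-methyl-4-oxobut-2-enoate | CCOC(=O)/C=C(\C)C=O | starting material
5 | cycloadduct, ethyl 5-(dimethylamino)-6-formyl-2,6-dimethyl-3-(TBS-oxy)cyclohex-3-ene-1-carboxylate; C1 Me β and CHO α, C10 ester β, C11 Me α, C14 NMe2 α | O=C[C@@]1(C)[C@@H](N(C)C)C=C(O[Si](C)(C)C(C)(C)C)[C@@H](C)[C@@H]1C(=O)OCC | intermediate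
6 | bromomagnesium alkoxide of the (2S)-vinyl carbinol formed from 5 | C=C[C@H](O[Mg]Br)[C@@]1(C)[C@@H](N(C)C)C=C(O[Si](C)(C)C(C)(C)C)[C@@H](C)[C@@H]1C(=O)OCC | intermediate
7 | (2S)-2-O-TBS vinyl carbinol still carrying the C14 amine and C12 silyl enol ether | C=C[C@H](O[Si](C)(C)C(C)(C)C)[C@@]1(C)[C@@H](N(C)C)C=C(O[Si](C)(C)C(C)(C)C)[C@@H](C)[C@@H]1C(=O)OCC | intermediate
8 | enone, ethyl 2,6-dimethyl-3-oxo-6-[(1S)-1-(TBS-oxy)prop-2-en-1-yl]cyclohex-4-ene-1-carboxylate; C1 Me β, C2 chain α, C10 ester β (C11 methyl drawn α, immaterial) | C=C[C@H](O[Si](C)(C)C(C)(C)C)[C@@]1(C)C=CC(=O)[C@@H](C)[C@@H]1C(=O)OCC | intermediate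
9 | potassium cross-conjugated dienolate of 8 (C11=C12–O−) | C=C[C@H](O[Si](C)(C)C(C)(C)C)[C@@]1(C)C=CC([O-])=C(C)[C@@H]1C(=O)OCC.[K+] | intermediate
10 | dienyl triflate, ethyl 2,6-dimethyl-6-[(1S)-1-(TBS-oxy)prop-2-en-1-yl]-3-(trifluoromethylsulfonyloxy)cyclohexa-2,4-diene-1-carboxylate | C=C[C@H](O[Si](C)(C)C(C)(C)C)[C@@]1(C)C=CC(OS(=O)(=O)C(F)(F)F)=C(C)[C@@H]1C(=O)OCC | intermediate
11 | diene ester, ethyl 2,6-dimethyl-6-[(1S)-1-(TBS-oxy)prop-2-en-1-yl]cyclohexa-2,4-diene-1-carboxylate | C=C[C@H](O[Si](C)(C)C(C)(C)C)[C@@]1(C)C=CC=C(C)[C@@H]1C(=O)OCC | intermediate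
12 | 2-methyl-2-(trimethylsilyloxy)but-3-yne | C#CC(C)(C)O[Si](C)(C)C | starting material
13 | lithium 3-methyl-3-(trimethylsilyloxy)but-1-yn-1-ide | [Li+].[C-]#CC(C)(C)O[Si](C)(C)C | intermediate
14 | lithium trifluoro[3-methyl-3-(trimethylsilyloxy)but-1-ynyl]borate | [Li+].F[B-](F)(F)C#CC(C)(C)O[Si](C)(C)C | intermediate
15 | ynone, 1-{2,6-dimethyl-6-[(1S)-1-(TBS-oxy)prop-2-en-1-yl]cyclohexa-2,4-dien-1-yl}-4-methyl-4-(trimethylsilyloxy)pent-2-yn-1-one (C9 ketone on C10 β) | C=C[C@H](O[Si](C)(C)C(C)(C)C)[C@@]1(C)C=CC=C(C)[C@@H]1C(=O)C#CC(C)(C)O[Si](C)(C)C | intermediate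
16 | 11α,12α-diol of 15 (C11 OH α and Me β, C12 OH α, C13=C14 kept) | C=C[C@H](O[Si](C)(C)C(C)(C)C)[C@@]1(C)C=C[C@@H](O)[C@@](C)(O)[C@@H]1C(=O)C#CC(C)(C)O[Si](C)(C)C | intermediate
17 | 13α,14α-epoxide of 16 | C=C[C@H](O[Si](C)(C)C(C)(C)C)[C@@]1(C)[C@H]2O[C@H]2[C@@H](O)[C@@](C)(O)[C@@H]1C(=O)C#CC(C)(C)O[Si](C)(C)C | intermediate
18 | 12-O-TBS ether of 17 (C11 OH free) | C=C[C@H](O[Si](C)(C)C(C)(C)C)[C@@]1(C)[C@H]2O[C@H]2[C@@H](O[Si](C)(C)C(C)(C)C)[C@@](C)(O)[C@@H]1C(=O)C#CC(C)(C)O[Si](C)(C)C | intermediate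
19 | (9S)-propargylic alcohol from 18 (O9 and O11 1,3-anti) | C=C[C@H](O[Si](C)(C)C(C)(C)C)[C@@]1(C)[C@H]2O[C@H]2[C@@H](O[Si](C)(C)C(C)(C)C)[C@@](C)(O)[C@@H]1[C@H](O)C#CC(C)(C)O[Si](C)(C)C | intermediate
20 | 9-O-acetate of 19 | C=C[C@H](O[Si](C)(C)C(C)(C)C)[C@@]1(C)[C@H]2O[C@H]2[C@@H](O[Si](C)(C)C(C)(C)C)[C@@](C)(O)[C@@H]1[C@H](OC(C)=O)C#CC(C)(C)O[Si](C)(C)C | intermediate
21 | tertiary propargylic alcohol (20 without the trimethylsilyl group) | C=C[C@H](O[Si](C)(C)C(C)(C)C)[C@@]1(C)[C@H]2O[C@H]2[C@@H](O[Si](C)(C)C(C)(C)C)[C@@](C)(O)[C@@H]1[C@H](OC(C)=O)C#CC(C)(C)O | intermediate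
22 | α-acetoxy enone, (9S)-9-acetoxy-8-oxo with C7H=CMe2, on the 2-O-TBS, 12-O-TBS, 11-hydroxy, 13α,14α-epoxy core | C=C[C@H](O[Si](C)(C)C(C)(C)C)[C@@]1(C)[C@H]2O[C@H]2[C@@H](O[Si](C)(C)C(C)(C)C)[C@@](C)(O)[C@@H]1[C@H](OC(C)=O)C(=O)C=C(C)C | intermediate
23 | methyl propanoate | CCC(=O)OC | starting material
24 | lithium enolate of methyl propanoate (methyl cis to OLi) | C/C=C(/OC)[O-].[Li+] | intermediate
25 | dilithium 8,11-bis-alkoxide of the aldol adduct (C8 and C17 as in the target) | C=C[C@H](O[Si](C)(C)C(C)(C)C)[C@@]1(C)[C@H]2O[C@H]2[C@@H](O[Si](C)(C)C(C)(C)C)[C@@](C)(O[Li])[C@@H]1[C@H](OC(C)=O)[C@](C=C(C)C)(O[Li])[C@@H](C)C(=O)OC | intermediate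
26 | aldol methyl ester with 8-O-TES and 11-O-TES (C8 bears isobutenyl, OTES, C9 and C17; C17 methyl as in the target) | C=C[C@H](O[Si](C)(C)C(C)(C)C)[C@@]1(C)[C@H]2O[C@H]2[C@@H](O[Si](C)(C)C(C)(C)C)[C@@](C)(O[Si](CC)(CC)CC)[C@@H]1[C@H](OC(C)=O)[C@](C=C(C)C)(O[Si](CC)(CC)CC)[C@@H](C)C(=O)OC | intermediate
27 | C7 aldehyde (26 with the isobutenyl group cut to CHO) | C=C[C@H](O[Si](C)(C)C(C)(C)C)[C@@]1(C)[C@H]2O[C@H]2[C@@H](O[Si](C)(C)C(C)(C)C)[C@@](C)(O[Si](CC)(CC)CC)[C@@H]1[C@H](OC(C)=O)[C@](C=O)(O[Si](CC)(CC)CC)[C@@H](C)C(=O)OC | intermediate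
28 | 3-chloro-1-(trimethylsilyl)prop-1-yne | ClCC#C[Si](C)(C)C | starting material
29 | 3-chloro-3-lithio-1-(trimethylsilyl)prop-1-yne (racemic, labile carbenoid) | Cl[CH-]C#C[Si](C)(C)C.[Li+] | intermediate
30 | [3-chloro-1-(trimethylsilyl)propa-1,2-dien-1-yl]zinc bromide | ClC=C=C([Zn]Br)[Si](C)(C)C | intermediate
31 | anti-chlorohydrin hydroxy ester (C7 OH, C6 Cl, C5≡C4–TMS; C6 and C7 as in the target) | C=C[C@H](O[Si](C)(C)C(C)(C)C)[C@@]1(C)[C@H]2O[C@H]2[C@@H](O[Si](C)(C)C(C)(C)C)[C@@](C)(O[Si](CC)(CC)CC)[C@@H]1[C@H](OC(C)=O)[C@]([C@@H](O)[C@@H](Cl)C#C[Si](C)(C)C)(O[Si](CC)(CC)CC)[C@@H](C)C(=O)OC | intermediate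
32 | γ-lactone (O7–C19) with 8-O-TES, 11-O-TES, 2-O-TBS, 12-O-TBS, 9-OAc, C6 chloride and TMS-alkyne | C=C[C@H](O[Si](C)(C)C(C)(C)C)[C@@]1(C)[C@H]2O[C@H]2[C@@H](O[Si](C)(C)C(C)(C)C)[C@@](C)(O[Si](CC)(CC)CC)[C@@H]1[C@H](OC(C)=O)[C@]1(O[Si](CC)(CC)CC)[C@@H](C)C(=O)O[C@H]1[C@@H](Cl)C#C[Si](C)(C)C | intermediate
33 | desilylated lactone: 2,8,11,12-tetraol, 9-acetate, 13α,14α-epoxide, C6 chloride, terminal alkyne, C3 vinyl | C=C[C@H](O)[C@@]1(C)[C@H]2O[C@H]2[C@@H](O)[C@@](C)(O)[C@@H]1[C@H](OC(C)=O)[C@]1(O)[C@@H](C)C(=O)O[C@H]1[C@@H](Cl)C#C | intermediate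
34 | 2,12-bis-butanoate of 33 (seco enyne) | C=C[C@H](OC(=O)CCC)[C@@]1(C)[C@H]2O[C@H]2[C@@H](OC(=O)CCC)[C@@](C)(O)[C@@H]1[C@H](OC(C)=O)[C@]1(O)[C@@H](C)C(=O)O[C@H]1[C@@H](Cl)C#C | intermediate
35 | triene (34 with the alkyne converted into a 2-substituted buta-1,3-diene) | C=C[C@H](OC(=O)CCC)[C@@]1(C)[C@H]2O[C@H]2[C@@H](OC(=O)CCC)[C@@](C)(O)[C@@H]1[C@H](OC(C)=O)[C@]1(O)[C@@H](C)C(=O)O[C@H]1[C@@H](Cl)C(=C)C=C | intermediate
36 | CNP0188106.1, (1S,2S,6S,7R,8R,9S,10S,11S,12R,13R,14R,17R)-9-acetoxy-2,12-bis(butanoyloxy)-6-chloro-13,14-epoxy-8,11-dihydroxybriara-3(Z),5(16)-diene 19,7-lactone | C=C1/C=C\[C@H](OC(=O)CCC)[C@@]2(C)[C@H]3O[C@H]3[C@@H](OC(=O)CCC)[C@@](C)(O)[C@@H]2[C@H](OC(C)=O)[C@]2(O)[C@@H](C)C(=O)O[C@H]2[C@H]1Cl | target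

**Totals**
Total step count: 18. Longest linear sequence: 18 steps (1 to 36); 4, 12, 23 and 28 are bought and enter directly.

**The three steps most likely to fail**

Step 2 (the new Diels–Alder reaction). The first bond joins two substituted carbons, the formyl group could react as a hetero-dienophile instead, and the enantioselectivity on this substrate class is untested. The fallback uses known reactions only, sets out from 4 and returns at 8. Pent-1-en-3-one is silylated (TBSOTf, Et3N) to (Z)-3-(TBS-oxy)penta-1,3-diene F1. A Diels–Alder reaction of 4 with F1 under a protonated o-tolyl oxazaborolidine activated by Tf2NH (a boron Lewis acid, so still metal-free; the siloxy-activated diene terminus bonds to the ester carbon) gives the silyl enol ether cycloadduct F2 with the same C1/C10 outcome. CH2=CHMgBr adds under Felkin–Anh control (C10 branch anti) to give the bromomagnesium alkoxide F3, which is trapped with TBSOTf as the bis-silyl ether F4. Saegusa–Ito oxidation of F4 with Pd(OAc)2 in MeCN converts the C12 silyl enol ether into the C13=C14 enone and delivers 8.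

Step 13 (propionate aldol). The α-acetoxy ketone is enolisable and carries a transferable acetate, and simple diastereoselection at C17 in an ester-enolate addition to a ketone is uncertain. Transmetalating the enolate with CeCl3 lowers its basicity without changing the products. The fallback gives up kinetic control at C17 and corrects it thermodynamically; it sets out from 22 and returns at 33. The C17-epimeric dilithium aldolate F5 that forms alongside 25 is silylated to the 17-epi aldol ester F6 and carried through steps 14 to 16 unchanged, giving the 17-epi aldehyde F7, the 17-epi chlorohydrin ester F8, the 17-epi lactone F9 and the 17-epi tetraol F10. DBU (0.3 equiv, toluene, 23 °C) then equilibrates F10 through the lactone enolate to 33, in which the C17 methyl is trans to the bulky C9 branch and cis to the small C8 hydroxyl.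

Step 18 (ring-closing enyne metathesis). The ten-membered ring is strained and the C3 vinyl group is hindered and deactivated by the neighbouring butanoate. The fallback cyclises before acylation; it sets out from 33 and returns at 36. The same ethene-mediated sequence is run on tetraol 33, whose free C2 allylic hydroxyl assists loading of ruthenium on the C3 alkene, giving the tetraol triene F11 and then the macrocyclic 2,12-diol F12. Butanoic anhydride with DMAP then acylates the two secondary hydroxyls of F12 to give 36.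

**Further compounds**
F1 | step 2 | (Z)-tert-butyl(dimethyl)(penta-1,3-dien-3-yloxy)silane | C\C=C(/O[Si](C)(C)C(C)(C)C)C=C
F2 | step 2 | ethyl 6-formyl-2,6-dimethyl-3-(TBS-oxy)cyclohex-3-ene-1-carboxylate (formyl and ester trans, C1/C10 as in 5) | O=C[C@@]1(C)CC=C(O[Si](C)(C)C(C)(C)C)[C@@H](C)[C@@H]1C(=O)OCC
F3 | step 2 | bromomagnesium alkoxide of the (2S)-vinyl carbinol from F2 | C=C[C@H](O[Mg]Br)[C@@]1(C)CC=C(O[Si](C)(C)C(C)(C)C)[C@@H](C)[C@@H]1C(=O)OCC
F4 | step 2 | ethyl 2,6-dimethyl-3-(TBS-oxy)-6-[(1S)-1-(TBS-oxy)prop-2-en-1-yl]cyclohex-3-ene-1-carboxylate | C=C[C@H](O[Si](C)(C)C(C)(C)C)[C@@]1(C)CC=C(O[Si](C)(C)C(C)(C)C)[C@@H](C)[C@@H]1C(=O)OCC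
F5 | step 13 | 17-epimer of dilithium aldolate 25 | C=C[C@H](O[Si](C)(C)C(C)(C)C)[C@@]1(C)[C@H]2O[C@H]2[C@@H](O[Si](C)(C)C(C)(C)C)[C@@](C)(O[Li])[C@@H]1[C@H](OC(C)=O)[C@](C=C(C)C)(O[Li])[C@H](C)C(=O)OC
F6 | step 13 | 17-epimer of aldol ester 26 | C=C[C@H](O[Si](C)(C)C(C)(C)C)[C@@]1(C)[C@H]2O[C@H]2[C@@H](O[Si](C)(C)C(C)(C)C)[C@@](C)(O[Si](CC)(CC)CC)[C@@H]1[C@H](OC(C)=O)[C@](C=C(C)C)(O[Si](CC)(CC)CC)[C@H](C)C(=O)OC
F7 | step 13 | 17-epimer of aldehyde 27 | C=C[C@H](O[Si](C)(C)C(C)(C)C)[C@@]1(C)[C@H]2O[C@H]2[C@@H](O[Si](C)(C)C(C)(C)C)[C@@](C)(O[Si](CC)(CC)CC)[C@@H]1[C@H](OC(C)=O)[C@](C=O)(O[Si](CC)(CC)CC)[C@H](C)C(=O)OC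
F8 | step 13 | 17-epimer of chlorohydrin ester 31 | C=C[C@H](O[Si](C)(C)C(C)(C)C)[C@@]1(C)[C@H]2O[C@H]2[C@@H](O[Si](C)(C)C(C)(C)C)[C@@](C)(O[Si](CC)(CC)CC)[C@@H]1[C@H](OC(C)=O)[C@]([C@@H](O)[C@@H](Cl)C#C[Si](C)(C)C)(O[Si](CC)(CC)CC)[C@H](C)C(=O)OC
F9 | step 13 | 17-epimer of lactone 32 | C=C[C@H](O[Si](C)(C)C(C)(C)C)[C@@]1(C)[C@H]2O[C@H]2[C@@H](O[Si](C)(C)C(C)(C)C)[C@@](C)(O[Si](CC)(CC)CC)[C@@H]1[C@H](OC(C)=O)[C@]1(O[Si](CC)(CC)CC)[C@H](C)C(=O)O[C@H]1[C@@H](Cl)C#C[Si](C)(C)C
F10 | step 13 | 17-epimer of tetraol 33 | C=C[C@H](O)[C@@]1(C)[C@H]2O[C@H]2[C@@H](O)[C@@](C)(O)[C@@H]1[C@H](OC(C)=O)[C@]1(O)[C@H](C)C(=O)O[C@H]1[C@@H](Cl)C#C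
F11 | step 18 | tetraol triene (33 with the alkyne converted into a 2-substituted buta-1,3-diene) | C=C[C@H](O)[C@@]1(C)[C@H]2O[C@H]2[C@@H](O)[C@@](C)(O)[C@@H]1[C@H](OC(C)=O)[C@]1(O)[C@@H](C)C(=O)O[C@H]1[C@@H](Cl)C(=C)C=C
F12 | step 18 | macrocyclic 2,12-diol (36 lacking both butanoyl groups) | C=C1/C=C\[C@H](O)[C@@]2(C)[C@H]3O[C@H]3[C@@H](O)[C@@](C)(O)[C@@H]2[C@H](OC(C)=O)[C@]2(O)[C@@H](C)C(=O)O[C@H]2[C@H]1Cl
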